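The benzene ring of ardisiphenol C is read as a cyclised tetraketide: C1, which carries the C17 chain, is the former carboxyl carbon of linoleic acid, C3 and C5 hold the ketide oxygens, and acetoxylated C6 marks the site of the polyketide's own carboxyl terminus. Everything rests on disconnecting the C1–C6 ring bond. An amine-mediated intramolecular aldol condensation of a linoleoyl diketo-dioxinone should forge that bond and build the whole arene in one operation, giving a resorcylate acetonide whose lactone carbon tags C6 for later carbon-to-oxygen exchange by Dakin oxidation. The precursor is a dioxinone-masked 3,5,7-triketo acid bearing the untouched (Z,Z)-skipped diene.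

Key step: step 4

Assumption: ring positions are numbered as in the target (C1 chain-bearing, C3 and C5 hydroxylated, C6 acetoxylated). Linoleic acid of high (9Z,12Z) purity is used, and all steps are run under argon with degassed solvents because the skipped diene autoxidises.

Step 1
Reactants: 1 linoleic acid, (9Z,12Z)-octadeca-9,12-dienoic acid
Product: 3 1-[(9Z,12Z)-octadeca-9,12-dienoyl]-1H-benzotriazole, via O-acylisourea 2 (not isolated)
Conditions: 1H-benzotriazole, DCC, CH2Cl2, 0 °C → rt
Reagents that add atoms: 1H-benzotriazole, c1ccc2[nH]nnc2c1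
Why: Carbodiimide (Steglich-type) activation turns the acid into an O-acylisourea that benzotriazole N1 intercepts to give the bench-stable N-acylbenzotriazole under neutral conditions that leave the (Z,Z)-diene untouched.

Step 2
Reactants: 4 2,2,6-trimethyl-4H-1,3-dioxin-4-one
Product: 6 2,2-dimethyl-6-(2-oxopropyl)-4H-1,3-dioxin-4-one, via lithium dienolate 5 (not isolated)
Conditions: LiN(SiMe3)2, THF, −78 °C; AcCl (0.5 equiv), −78 °C; aq. NH4Cl
Reagents that add atoms: acetyl chloride, CC(Cl)=O
Why: γ-Deprotonation of the vinylogous ester gives the lithium dienolate, which should undergo γ-selective C-acylation (crossed Claisen condensation) with acetyl chloride, the dienolate being used in two-fold excess because the product is more acidic than 4.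

Step 3
Reactants: 6 2,2-dimethyl-6-(2-oxopropyl)-4H-1,3-dioxin-4-one; 3 1-[(9Z,12Z)-octadeca-9,12-dienoyl]-1H-benzotriazole
Product: 8 6-[(12Z,15Z)-2,4-dioxohenicosa-12,15-dien-1-yl]-2,2-dimethyl-4H-1,3-dioxin-4-one, via dilithium dianion 7 (not isolated)
Conditions: 6 (2 equiv), LiN(i-Pr)2 (4 equiv), THF, −78 °C; then 3 (1 equiv), −78 → −40 °C; aq. NH4Cl
Reagents that add atoms: none
Why: The dianion of the keto-dioxinone should react at its last-formed, most basic terminal carbon in a crossed Claisen condensation with the N-acylbenzotriazole, a neutral acyl donor that resists over-addition, while the remote diene is inert to the fully consumed amide base at low temperature.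

Step 4
Reactants: 8 6-[(12Z,15Z)-2,4-dioxohenicosa-12,15-dien-1-yl]-2,2-dimethyl-4H-1,3-dioxin-4-one (used crude)
Product: 10 5-[(8Z,11Z)-heptadeca-8,11-dien-1-yl]-7-hydroxy-2,2-dimethyl-4H-1,3-benzodioxin-4-one, via aldol adduct 9 (not isolated)
Conditions: Et3N (5 equiv), CH2Cl2, rt; dilute aq. HCl wash
Reagents that add atoms: none
Why: Et3N reversibly enolises the diketone/dioxinone array, and the dioxinone C5 carbon (nucleophilic through the O–C6=C5 enol-ether unit and its γ-deprotonated dienolate) adds to the linoleoyl ketone to give the cyclic aldol 9; E1cB loss of water and tautomerisation of the remaining ring ketone should then deliver the phenol, with aromatisation as the driving force. The closest known reaction type is the base-mediated intramolecular aldol condensation and aromatisation of diketo-dioxinones to resorcylate acetonides, the laboratory version of the orsellinate-type polyketide fold. The single ring closes in a 6-(enolendo)-exo-trig mode and the new bond becomes C1–C6 of the arene. No stereocentre is set: the carbinol centre of 9 is racemic and is erased on dehydration, and the remote (Z,Z)-diene meets only a tertiary amine at room temperature. The selectivity required is C-aldol closure and not Claisen-type acyl transfer or O-cyclisation to a pyranone; it is secured because the terminal carboxyl is locked in the acetonide lactone, a poor acyl donor below its thermolysis temperature, and because attack of C5 on the nearer ketone would need a four-membered ring.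

Step 5
Reactants: 10 5-[(8Z,11Z)-heptadeca-8,11-dien-1-yl]-7-hydroxy-2,2-dimethyl-4H-1,3-benzodioxin-4-one
Product: 11 7-[(tert-butyldimethylsilyl)oxy]-5-[(8Z,11Z)-heptadeca-8,11-dien-1-yl]-2,2-dimethyl-4H-1,3-benzodioxin-4-one
Conditions: TBSCl, imidazole, DMF, rt
Reagents that add atoms: tert-butyldimethylsilyl chloride, CC(C)(C)[Si](C)(C)Cl
Why: Imidazole-promoted silylation of the only free phenol removes the acidic proton that would otherwise consume hydride and deactivate the lactone carbonyl in the reduction that follows.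

Step 6
Reactants: 11 7-[(tert-butyldimethylsilyl)oxy]-5-[(8Z,11Z)-heptadeca-8,11-dien-1-yl]-2,2-dimethyl-4H-1,3-benzodioxin-4-one
Product: 13 4-[(tert-butyldimethylsilyl)oxy]-2-[(8Z,11Z)-heptadeca-8,11-dien-1-yl]-6-hydroxybenzaldehyde, via (i-Bu)2Al lactolate 12 (not isolated)
Conditions: (i-Bu)2AlH (1.2 equiv), CH2Cl2, −78 °C; MeOH quench at −78 °C, then aq. potassium sodium tartrate (KNaC4H4O6), rt
Reagents that add atoms: none
Why: Partial hydride reduction of the aryl lactone (ester-to-aldehyde reduction with (i-Bu)2AlH) should stop at the tetrahedral aluminium lactolate at −78 °C, and aqueous work-up collapses this mixed acetal with loss of acetone to the hydrogen-bonded salicylaldehyde, a known behaviour of 2,2-dimethyl-1,3-benzodioxin-4-ones.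

Step 7
Reactants: 13 4-[(tert-butyldimethylsilyl)oxy]-2-[(8Z,11Z)-heptadeca-8,11-dien-1-yl]-6-hydroxybenzaldehyde
Product: 14 2,4-bis[(tert-butyldimethylsilyl)oxy]-6-[(8Z,11Z)-heptadeca-8,11-dien-1-yl]benzaldehyde
Conditions: TBSCl, imidazole, DMF, rt
Reagents that add atoms: tert-butyldimethylsilyl chloride, CC(C)(C)[Si](C)(C)Cl
Why: Standard silylation of the chelated ortho phenol blocks the future C5 oxygen, so that only the oxygen created next at C6 can be acetylated.

Step 8
Reactants: 14 2,4-bis[(tert-butyldimethylsilyl)oxy]-6-[(8Z,11Z)-heptadeca-8,11-dien-1-yl]benzaldehyde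
Product: 16 2,4-bis[(tert-butyldimethylsilyl)oxy]-6-[(8Z,11Z)-heptadeca-8,11-dien-1-yl]phenol, via aryl formate 15 (not isolated)
Conditions: 30% aq. H2O2, KHSO4 (cat.), MeOH–CH2Cl2, 0 °C → rt; aq. Na2S2O3
Reagents that add atoms: hydrogen peroxide, OO
Why: In this acid-catalysed Dakin oxidation (a Baeyer–Villiger-type aryl shift) H2O2 adds to the aldehyde, the electron-rich aryl group with ortho and para silyloxy donors migrates to oxygen to give the aryl formate, and acidic methanol transesterifies it to the phenol, while metal-free H2O2, unlike a peracid, does not epoxidise the isolated Z-alkenes.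

Step 9
Reactants: 16 2,4-bis[(tert-butyldimethylsilyl)oxy]-6-[(8Z,11Z)-heptadeca-8,11-dien-1-yl]phenol
Product: 17 2,4-bis[(tert-butyldimethylsilyl)oxy]-6-[(8Z,11Z)-heptadeca-8,11-dien-1-yl]phenyl acetate
Conditions: Ac2O, pyridine, DMAP (cat.), CH2Cl2, 0 °C
Reagents that add atoms: acetic anhydride, CC(=O)OC(C)=O
Why: DMAP-catalysed acetylation of the single free, flanked phenol should be fast at 0 °C and uses no strong base, which keeps the neighbouring silyl group from migrating before the acetate is in place.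

Step 10
Reactants: 17 2,4-bis[(tert-butyldimethylsilyl)oxy]-6-[(8Z,11Z)-heptadeca-8,11-dien-1-yl]phenyl acetate
Product: 18 ardisiphenol C, 2-[(8Z,11Z)-heptadeca-8,11-dien-1-yl]-4,6-dihydroxyphenyl acetate
Conditions: HF·pyridine, pyridine, THF, 0 °C → rt
Reagents that add atoms: none
Why: Fluoride-mediated cleavage of both aryl silyl ethers with weakly acidic, pyridine-buffered HF keeps the liberated phenols protonated, so the aryl acetate should be neither hydrolysed nor transferred to the adjacent C5 oxygen.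

Compound list
1 | linoleic acid, (9Z,12Z)-octadeca-9,12-dienoic acid | CCCCC/C=C\C/C=C\CCCCCCCC(=O)O | starting material
2 | O-[(9Z,12Z)-octadeca-9,12-dienoyl]-N,N'-dicyclohexylisourea | CCCCC/C=C\C/C=C\CCCCCCCC(=O)OC(=NC1CCCCC1)NC1CCCCC1 | intermediate (not isolated)
3 | 1-[(9Z,12Z)-octadeca-9,12-dienoyl]-1H-benzotriazole | CCCCC/C=C\C/C=C\CCCCCCCC(=O)n1nnc2ccccc21 | intermediate
4 | 2,2,6-trimethyl-4H-1,3-dioxin-4-one | CC1=CC(=O)OC(C)(C)O1 | starting material
5 | lithium 2,2-dimethyl-6-methylidene-6H-1,3-dioxin-4-olate (γ-dienolate of 4) | [Li+].C=C1C=C([O-])OC(C)(C)O1 | intermediate (not isolated)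
6 | 2,2-dimethyl-6-(2-oxopropyl)-4H-1,3-dioxin-4-one | CC(=O)CC1=CC(=O)OC(C)(C)O1 | intermediate
7 | dilithium 2,2-dimethyl-6-(2-oxidoprop-2-en-1-ylidene)-6H-1,3-dioxin-4-olate (dianion of 6) | [Li+].[Li+].C=C([O-])C=C1C=C([O-])OC(C)(C)O1 | intermediate (not isolated)
8 | 6-[(12Z,15Z)-2,4-dioxohenicosa-12,15-dien-1-yl]-2,2-dimethyl-4H-1,3-dioxin-4-one | CCCCC/C=C\C/C=C\CCCCCCCC(=O)CC(=O)CC1=CC(=O)OC(C)(C)O1 | intermediate (key-step precursor)
9 | 5-[(8Z,11Z)-heptadeca-8,11-dien-1-yl]-5-hydroxy-2,2-dimethyl-5,6-dihydro-4H-1,3-benzodioxine-4,7(8H)-dione (racemic aldol adduct) | CCCCC/C=C\C/C=C\CCCCCCCC1(O)CC(=O)CC2=C1C(=O)OC(C)(C)O2 | intermediate (not isolated)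
10 | 5-[(8Z,11Z)-heptadeca-8,11-dien-1-yl]-7-hydroxy-2,2-dimethyl-4H-1,3-benzodioxin-4-one | CCCCC/C=C\C/C=C\CCCCCCCc1cc(O)cc2OC(C)(C)OC(=O)c12 | intermediate (key-step product)
11 | 7-[(tert-butyldimethylsilyl)oxy]-5-[(8Z,11Z)-heptadeca-8,11-dien-1-yl]-2,2-dimethyl-4H-1,3-benzodioxin-4-one | CCCCC/C=C\C/C=C\CCCCCCCc1cc(O[Si](C)(C)C(C)(C)C)cc2OC(C)(C)OC(=O)c12 | intermediate
12 | 7-[(tert-butyldimethylsilyl)oxy]-4-[(diisobutylalumanyl)oxy]-5-[(8Z,11Z)-heptadeca-8,11-dien-1-yl]-2,2-dimethyl-4H-1,3-benzodioxine (racemic (i-Bu)2Al lactolate) | CCCCC/C=C\C/C=C\CCCCCCCc1cc(O[Si](C)(C)C(C)(C)C)cc2OC(C)(C)OC(O[Al](CC(C)C)CC(C)C)c12 | intermediate (not isolated)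
13 | 4-[(tert-butyldimethylsilyl)oxy]-2-[(8Z,11Z)-heptadeca-8,11-dien-1-yl]-6-hydroxybenzaldehyde | CCCCC/C=C\C/C=C\CCCCCCCc1cc(O[Si](C)(C)C(C)(C)C)cc(O)c1C=O | intermediate
14 | 2,4-bis[(tert-butyldimethylsilyl)oxy]-6-[(8Z,11Z)-heptadeca-8,11-dien-1-yl]benzaldehyde | CCCCC/C=C\C/C=C\CCCCCCCc1cc(O[Si](C)(C)C(C)(C)C)cc(O[Si](C)(C)C(C)(C)C)c1C=O | intermediate
15 | 2,4-bis[(tert-butyldimethylsilyl)oxy]-6-[(8Z,11Z)-heptadeca-8,11-dien-1-yl]phenyl formate | CCCCC/C=C\C/C=C\CCCCCCCc1cc(O[Si](C)(C)C(C)(C)C)cc(O[Si](C)(C)C(C)(C)C)c1OC=O | intermediate (not isolated)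
16 | 2,4-bis[(tert-butyldimethylsilyl)oxy]-6-[(8Z,11Z)-heptadeca-8,11-dien-1-yl]phenol | CCCCC/C=C\C/C=C\CCCCCCCc1cc(O[Si](C)(C)C(C)(C)C)cc(O[Si](C)(C)C(C)(C)C)c1O | intermediate
17 | 2,4-bis[(tert-butyldimethylsilyl)oxy]-6-[(8Z,11Z)-heptadeca-8,11-dien-1-yl]phenyl acetate | CCCCC/C=C\C/C=C\CCCCCCCc1cc(O[Si](C)(C)C(C)(C)C)cc(O[Si](C)(C)C(C)(C)C)c1OC(C)=O | intermediate
18 | ardisiphenol C, 2-[(8Z,11Z)-heptadeca-8,11-dien-1-yl]-4,6-dihydroxyphenyl acetate | CCCCC/C=C\C/C=C\CCCCCCCc1cc(O)cc(O)c1OC(C)=O | target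

Total step count: 10 steps.
Longest linear sequence: 9 steps (steps 2 to 10 from 4, or steps 1 and 3 to 10 from 1).

Steps most likely to fail

Step 4 (key step). The closure may stall at the hydrated stage 9, or the enolised triketide may drift into O-cyclisation and dioxinone fragmentation, so that pyranone-type material forms in place of the arene. The fallback sets out from 8 and comes back to the route at 14. Compound 8 is heated in toluene at 110 °C with methanol, so that retro-hetero-Diels–Alder loss of acetone releases an acylketene that methanol traps as methyl (15Z,18Z)-3,5,7-trioxotetracosa-15,18-dienoate F1. Cs2CO3 in MeOH followed by AcOH should then effect the same C1–C6 aldol aromatisation on the open-chain ester and give methyl 2-[(8Z,11Z)-heptadeca-8,11-dien-1-yl]-4,6-dihydroxybenzoate F2. Double silylation (TBSOTf, 2,6-lutidine, CH2Cl2, 0 °C) should give methyl 2,4-bis[(tert-butyldimethylsilyl)oxy]-6-[(8Z,11Z)-heptadeca-8,11-dien-1-yl]benzoate F3. Reduction with (i-Bu)2AlH (CH2Cl2, −78 → 0 °C) should give {2,4-bis[(tert-butyldimethylsilyl)oxy]-6-[(8Z,11Z)-heptadeca-8,11-dien-1-yl]phenyl}methanol F4, and MnO2 in CH2Cl2 should oxidise this benzylic alcohol to aldehyde 14.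

Step 8. The acid may strip an aryl silyl ether, aryl migration may be slow at the doubly ortho-substituted aldehyde, or performic acid arising from the released formate may epoxidise the diene. The fallback sets out from 13 and comes back at 16. The free ortho-hydroxy aldehyde 13 is submitted to the classical phenoxide-assisted Dakin oxidation (H2O2, NaHCO3, THF–H2O, 0 °C, degassed), which should give 5-[(tert-butyldimethylsilyl)oxy]-3-[(8Z,11Z)-heptadeca-8,11-dien-1-yl]benzene-1,2-diol F5. Site-selective mono-silylation of the less hindered hydroxyl, the one flanked by a ring hydrogen and not by the alkyl chain (TBSCl 1 equiv, imidazole, CH2Cl2, −20 °C), should then deliver 16.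

Step 3. Proton transfer from the more acidic product to unreacted dianion, O-acylation, or premature condensation of the polyanion may each waste the linoleoyl donor. The fallback sets out from 4 and 1 and comes back at 8. Dienolate 5, made from 4 as in step 2, is acylated with allyl 3-chloro-3-oxopropanoate to give allyl 4-(2,2-dimethyl-4-oxo-4H-1,3-dioxin-6-yl)-3-oxobutanoate F6. Acid 1 is converted with (COCl)2 and catalytic DMF into (9Z,12Z)-octadeca-9,12-dienoyl chloride F7. Soft enolisation of F6 (MgCl2, pyridine, CH2Cl2, 0 °C) and C-acylation with F7 at the carbon between ketone and ester should give allyl (11Z,14Z)-2-[(2,2-dimethyl-4-oxo-4H-1,3-dioxin-6-yl)acetyl]-3-oxoicosa-11,14-dienoate F8. Pd(PPh3)4 (zerovalent palladium) with morpholine in THF then removes the allyl ester in a Tsuji–Trost-type deallylation, and the resulting β-keto acid decarboxylates to 8.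

Further compounds
F1 | step 4 | methyl (15Z,18Z)-3,5,7-trioxotetracosa-15,18-dienoate | CCCCC/C=C\C/C=C\CCCCCCCC(=O)CC(=O)CC(=O)CC(=O)OC
F2 | step 4 | methyl 2-[(8Z,11Z)-heptadeca-8,11-dien-1-yl]-4,6-dihydroxybenzoate | CCCCC/C=C\C/C=C\CCCCCCCc1cc(O)cc(O)c1C(=O)OC
F3 | step 4 | methyl 2,4-bis[(tert-butyldimethylsilyl)oxy]-6-[(8Z,11Z)-heptadeca-8,11-dien-1-yl]benzoate | CCCCC/C=C\C/C=C\CCCCCCCc1cc(O[Si](C)(C)C(C)(C)C)cc(O[Si](C)(C)C(C)(C)C)c1C(=O)OC
F4 | step 4 | {2,4-bis[(tert-butyldimethylsilyl)oxy]-6-[(8Z,11Z)-heptadeca-8,11-dien-1-yl]phenyl}methanol | CCCCC/C=C\C/C=C\CCCCCCCc1cc(O[Si](C)(C)C(C)(C)C)cc(O[Si](C)(C)C(C)(C)C)c1CO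
F5 | step 8 | 5-[(tert-butyldimethylsilyl)oxy]-3-[(8Z,11Z)-heptadeca-8,11-dien-1-yl]benzene-1,2-diol | CCCCC/C=C\C/C=C\CCCCCCCc1cc(O[Si](C)(C)C(C)(C)C)cc(O)c1O
F6 | step 3 | allyl 4-(2,2-dimethyl-4-oxo-4H-1,3-dioxin-6-yl)-3-oxobutanoate | C=CCOC(=O)CC(=O)CC1=CC(=O)OC(C)(C)O1
F7 | step 3 | (9Z,12Z)-octadeca-9,12-dienoyl chloride | CCCCC/C=C\C/C=C\CCCCCCCC(=O)Cl
F8 | step 3 | allyl (11Z,14Z)-2-[(2,2-dimethyl-4-oxo-4H-1,3-dioxin-6-yl)acetyl]-3-oxoicosa-11,14-dienoate (racemic, enolisable) | C=CCOC(=O)C(C(=O)CC1=CC(=O)OC(C)(C)O1)C(=O)CCCCCCC/C=C\C/C=C\CCCCC
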